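The bond on which everything rests joins the ketone carbon to ring A (the trioxygenated ring), at the ring carbon para to the central oxygen and meta to both flanking oxygens, a position that Friedel–Crafts acylation of this ring would not choose. An iodide placed on that carbon is added, by a chromium–nickel mediated Nozaki–Hiyama–Kishi reaction, to the CH2–CHO arm of ring B (the meta-linked ring). This one operation forms the aryl–carbinol bond and closes the 18-membered ring. The precursor is the open-chain tetra-aryl chain with both diaryl ethers and the bibenzyl bridge in place, three methyl ethers, the iodide on ring A and the arylacetaldehyde on ring B. Oxidation and demethylation then give marchantin G.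

Key step: step 11

Assumptions and remarks on the chemistry:
- Ring lettering: A is the trioxygenated ring bearing the carbonyl, B the meta-linked ring bearing the CH2 next to the carbonyl, C the 1,2,3-trisubstituted ring, D the para-linked ring. The target has no stereocentre.
- The iodine is introduced in step 1 by iodinating o-vanillin para to its hydroxyl, so no halogen exchange is needed later.
- The ring A aldehyde is converted into the phenol after O-methylation, so a peracid Baeyer–Villiger oxidation is used; alkaline peroxide needs a free ortho or para hydroxyl.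
- The stilbene 14 is carried as an E/Z mixture because both isomers give the same bibenzyl in step 9.

Step 1
Reactants: 1 o-vanillin (2-hydroxy-3-methoxybenzaldehyde)
Product: 2 2-hydroxy-5-iodo-3-methoxybenzaldehyde
Conditions: NIS, TFA (cat.), MeCN, rt
Reagents that add atoms: N-iodosuccinimide, O=C1CCC(=O)N1I
Why: Electrophilic aromatic iodination, in which the free phenol should direct the iodine to its open para position (C5), the only strongly activated site, as in the known halogenations of o-vanillin.

Step 2
Reactants: 2 2-hydroxy-5-iodo-3-methoxybenzaldehyde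
Product: 3 5-iodo-2,3-dimethoxybenzaldehyde
Conditions: MeI, K2CO3, DMF, rt
Reagents that add atoms: iodomethane, CI
Why: Williamson O-methylation of the phenoxide, the only acidic site in the molecule.

Step 3
Reactants: 3 5-iodo-2,3-dimethoxybenzaldehyde
Product: 5 5-iodo-2,3-dimethoxyphenol, via 5-iodo-2,3-dimethoxyphenyl formate 4 (not isolated)
Conditions: mCPBA, CH2Cl2, 0 °C to rt; then K2CO3 (cat.), MeOH, rt
Reagents that add atoms: 3-chloroperoxybenzoic acid, OOC(=O)c1cccc(Cl)c1
Why: Baeyer–Villiger oxidation in which the electron-rich aryl group with its ortho methoxy should migrate to give the aryl formate, which base-catalysed methanolysis cleaves to the phenol, while the aryl iodide is not expected to be oxidised without strong acid.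

Step 4
Reactants: 5 5-iodo-2,3-dimethoxyphenol; 6 4-fluorobenzaldehyde
Product: 7 4-(5-iodo-2,3-dimethoxyphenoxy)benzaldehyde
Conditions: K2CO3, DMF, 120 °C
Reagents that add atoms: none
Why: Nucleophilic aromatic substitution (addition–elimination) of the fluoride para to the formyl group by the phenoxide, and with no copper present the aryl iodide should stay inert.

Step 5
Reactants: 7 4-(5-iodo-2,3-dimethoxyphenoxy)benzaldehyde
Product: 8 [4-(5-iodo-2,3-dimethoxyphenoxy)phenyl]methanol
Conditions: NaBH4, MeOH, 0 °C
Reagents that add atoms: none
Why: Chemoselective hydride reduction of the aldehyde, which leaves the aryl iodide and the ethers untouched.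

Step 6
Reactants: 8 [4-(5-iodo-2,3-dimethoxyphenoxy)phenyl]methanol
Product: 9 {[4-(5-iodo-2,3-dimethoxyphenoxy)phenyl]methyl}triphenylphosphonium bromide
Conditions: PPh3·HBr, MeCN, reflux
Reagents that add atoms: triphenylphosphine hydrobromide, [Br-].[PH+](c1ccccc1)(c1ccccc1)c1ccccc1
Why: Acid-promoted substitution at the electron-rich para-aryloxy benzylic alcohol by triphenylphosphine, a known one-step conversion of benzylic alcohols into Wittig salts with loss of water.

Step 7
Reactants: 10 2-fluoro-3-methoxybenzaldehyde; 11 3-(2-hydroxyethyl)phenol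
Product: 12 2-[3-(2-hydroxyethyl)phenoxy]-3-methoxybenzaldehyde
Conditions: K2CO3, DMF, 110 °C
Reagents that add atoms: none
Why: Nucleophilic aromatic substitution of the fluoride ortho to the formyl group, in which K2CO3 deprotonates only the phenol so that the primary alcohol stays free.

Step 8
Reactants: 9 {[4-(5-iodo-2,3-dimethoxyphenoxy)phenyl]methyl}triphenylphosphonium bromide; 12 2-[3-(2-hydroxyethyl)phenoxy]-3-methoxybenzaldehyde
Product: 14 2-{3-[2-{2-[4-(5-iodo-2,3-dimethoxyphenoxy)phenyl]ethenyl}-6-methoxyphenoxy]phenyl}ethanol (E/Z mixture), via phosphonium ylide 13 (not isolated)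
Conditions: K2CO3, 18-crown-6 (cat.), CH2Cl2, reflux
Reagents that add atoms: none
Why: Wittig olefination of a semi-stabilised benzylic ylide generated under mild solid–liquid phase-transfer conditions, which should tolerate the free alcohol and the aryl iodide.

Step 9
Reactants: 14 2-{3-[2-{2-[4-(5-iodo-2,3-dimethoxyphenoxy)phenyl]ethenyl}-6-methoxyphenoxy]phenyl}ethanol (E/Z mixture)
Product: 15 2-{3-[2-{2-[4-(5-iodo-2,3-dimethoxyphenoxy)phenyl]ethyl}-6-methoxyphenoxy]phenyl}ethanol
Conditions: TsNHNH2, NaOAc, DME/H2O, reflux
Reagents that add atoms: none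
Why: Diimide reduction, a concerted syn transfer of two hydrogens from HN=NH, should saturate the stilbene double bond without the hydrodeiodination that catalytic hydrogenation would risk.

Step 10
Reactants: 15 2-{3-[2-{2-[4-(5-iodo-2,3-dimethoxyphenoxy)phenyl]ethyl}-6-methoxyphenoxy]phenyl}ethanol
Product: 16 {3-[2-{2-[4-(5-iodo-2,3-dimethoxyphenoxy)phenyl]ethyl}-6-methoxyphenoxy]phenyl}acetaldehyde
Conditions: Dess–Martin periodinane, CH2Cl2, 0 °C to rt; short silica plug, used at once
Reagents that add atoms: none
Why: Dess–Martin oxidation should stop at the aldehyde under nearly neutral, non-enolising conditions, and the labile arylacetaldehyde is taken directly into the ring closure.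

Step 11
Reactants: 16 {3-[2-{2-[4-(5-iodo-2,3-dimethoxyphenoxy)phenyl]ethyl}-6-methoxyphenoxy]phenyl}acetaldehyde
Product: 17 macrocyclic benzylic alcohol (tri-O-methyl carbinol of the 18-membered ring, ring A–CH(OH)–CH2–ring B, racemic)
Conditions: CrCl2 (8 equiv), NiCl2 (5 mol%), degassed DMF, slow addition of 16 to about 2 mM, rt to 50 °C; aqueous work-up
Reagents that add atoms: none
Why: Divalent chromium reduces NiCl2 to zerovalent nickel, which inserts into the C–I bond of ring A; transmetalation to trivalent chromium gives an arylchromium species that adds 1,2 to the aldehyde, and the chromium alkoxide is hydrolysed on work-up. The closest known reaction type is the Nozaki–Hiyama–Kishi coupling of aryl and alkenyl iodides with aldehydes, including its macrocyclising variants. The 18-membered ring is closed by an intramolecular 18-exo-trig attack of the ring A carbon on the carbonyl carbon, helped by slow addition at high dilution and by the two diaryl ether hinges and the flexible bibenzyl bridge, which let the chain ends meet without strain. The new carbinol centre has no controlling element and should form as a racemate, which is of no consequence because step 12 oxidises it to the ketone. The step needs carbonyl addition to win over aldol reaction, loss of iodine by protonation and biaryl homocoupling; the non-basic arylchromium reagent spares the enolisable arylacetaldehyde, the low nickel loading and dilution hold back homocoupling, and the attachment site on ring A is fixed by the iodide, which sits between two ring hydrogens and is unhindered.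

Step 12
Reactants: 17 macrocyclic benzylic alcohol (racemic)
Product: 18 marchantin G trimethyl ether (macrocyclic aryl benzyl ketone)
Conditions: Dess–Martin periodinane, CH2Cl2, rt
Reagents that add atoms: none
Why: Dess–Martin oxidation of the secondary benzylic carbinol to the aryl ketone, which removes the only stereocentre.

Step 13
Reactants: 18 marchantin G trimethyl ether
Product: 19 marchantin G
Conditions: BBr3 (excess), CH2Cl2, −78 °C to rt; then H2O
Reagents that add atoms: none
Why: Lewis-acid ether cleavage by BBr3 (coordination at oxygen, then bromide attack on the methyl carbon) should remove the three aryl methyl ethers, while the diaryl ethers, which carry no sp3 carbon on oxygen, and the ketone survive.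

Compound list
1 | o-vanillin (2-hydroxy-3-methoxybenzaldehyde) | O=Cc1cccc(OC)c1O | starting material
2 | 2-hydroxy-5-iodo-3-methoxybenzaldehyde | O=Cc1cc(I)cc(OC)c1O | intermediate
3 | 5-iodo-2,3-dimethoxybenzaldehyde | O=Cc1cc(I)cc(OC)c1OC | intermediate
4 | 5-iodo-2,3-dimethoxyphenyl formate | O=COc1cc(I)cc(OC)c1OC | intermediate (not isolated)
5 | 5-iodo-2,3-dimethoxyphenol | Oc1cc(I)cc(OC)c1OC | intermediate
6 | 4-fluorobenzaldehyde | O=Cc1ccc(F)cc1 | starting material
7 | 4-(5-iodo-2,3-dimethoxyphenoxy)benzaldehyde | O=Cc1ccc(cc1)Oc1cc(I)cc(OC)c1OC | intermediate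
8 | [4-(5-iodo-2,3-dimethoxyphenoxy)phenyl]methanol | OCc1ccc(cc1)Oc1cc(I)cc(OC)c1OC | intermediate
9 | {[4-(5-iodo-2,3-dimethoxyphenoxy)phenyl]methyl}triphenylphosphonium bromide | [Br-].COc1cc(I)cc(Oc2ccc(C[P+](c3ccccc3)(c3ccccc3)c3ccccc3)cc2)c1OC | intermediate
10 | 2-fluoro-3-methoxybenzaldehyde | COc1cccc(C=O)c1F | starting material
11 | 3-(2-hydroxyethyl)phenol | OCCc1cccc(O)c1 | starting material
12 | 2-[3-(2-hydroxyethyl)phenoxy]-3-methoxybenzaldehyde | O=Cc1cccc(OC)c1Oc1cccc(CCO)c1 | intermediate
13 | phosphonium ylide from 9 ({[4-(5-iodo-2,3-dimethoxyphenoxy)phenyl]methylidene}triphenylphosphorane) | COc1cc(I)cc(Oc2ccc(C=P(c3ccccc3)(c3ccccc3)c3ccccc3)cc2)c1OC | intermediate (not isolated)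
14 | 2-{3-[2-{2-[4-(5-iodo-2,3-dimethoxyphenoxy)phenyl]ethenyl}-6-methoxyphenoxy]phenyl}ethanol (E/Z mixture, geometry left undefined) | OCCc1cccc(c1)Oc1c(OC)cccc1C=Cc1ccc(cc1)Oc1cc(I)cc(OC)c1OC | intermediate
15 | 2-{3-[2-{2-[4-(5-iodo-2,3-dimethoxyphenoxy)phenyl]ethyl}-6-methoxyphenoxy]phenyl}ethanol | OCCc1cccc(c1)Oc1c(OC)cccc1CCc1ccc(cc1)Oc1cc(I)cc(OC)c1OC | intermediate
16 | {3-[2-{2-[4-(5-iodo-2,3-dimethoxyphenoxy)phenyl]ethyl}-6-methoxyphenoxy]phenyl}acetaldehyde (seco iodo aldehyde) | O=CCc1cccc(c1)Oc1c(OC)cccc1CCc1ccc(cc1)Oc1cc(I)cc(OC)c1OC | intermediate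
17 | macrocyclic benzylic alcohol (racemic) | OC1Cc2cccc(c2)Oc2c(OC)cccc2CCc2ccc(cc2)Oc2cc1cc(OC)c2OC | intermediate
18 | marchantin G trimethyl ether | O=C1Cc2cccc(c2)Oc2c(OC)cccc2CCc2ccc(cc2)Oc2cc1cc(OC)c2OC | intermediate
19 | marchantin G | O=C1Cc2cccc(c2)Oc2c(O)cccc2CCc2ccc(cc2)Oc2cc1cc(O)c2O | target

Total step count: 13
Longest linear sequence: 12 steps (steps 1 to 6, then 8 to 13, from o-vanillin 1)

Steps most likely to fail

Step 11. The aryl–metal intermediate may be protonated, so that iodine is lost without ring closure, or chain-to-chain coupling may outrun closure of the large ring. The fallback changes the way the aryl group is delivered and sets out from iodo alcohol 15. Miyaura borylation (PdCl2(dppf), bis(pinacolato)diboron, KOAc, dioxane, 80 °C) should give the ring A pinacol boronate alcohol F1, and Dess–Martin oxidation the boronate aldehyde F2. Intramolecular 1,2-addition of the arylboronate to the aldehyde, catalysed by [Rh(cod)OH]2 in dioxane/water at high dilution, then closes the same bond. This is the known rhodium-catalysed addition of arylboron reagents to aldehydes; it is redox-neutral at monovalent rhodium and has no reductive dehalogenation pathway. The fallback comes back to the route at carbinol 17.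

Step 10. The arylacetaldehyde may be over-oxidised, or may enolise and then self-condense or autoxidise during oxidation and isolation. The fallback reaches the same aldehyde by reduction of an ester and sets out from fluoroaldehyde 10. Substitution of the fluoride by methyl (3-hydroxyphenyl)acetate (COC(=O)Cc1cccc(O)c1; K2CO3, DMF, 100 °C) should give methyl [3-(2-formyl-6-methoxyphenoxy)phenyl]acetate F3. Wittig reaction with phosphonium salt 9 (K2CO3, 18-crown-6, CH2Cl2, through ylide 13) gives the stilbene ester F4 as an E/Z mixture, and diimide reduction (TsNHNH2, NaOAc, DME/H2O) the bibenzyl ester F5. Partial reduction with i-Bu2AlH (toluene/CH2Cl2, −78 °C, cold quench with aqueous potassium sodium tartrate) holds the product as an aluminium hemiacetal until work-up and releases the aldehyde without oxidant or acid. The fallback comes back to the route at aldehyde 16, which is used crude in step 11.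

Step 7. Displacement of a fluoride that lies between the formyl group and an electron-donating methoxy group may be slow, and the aldehyde may degrade at the temperature required. The fallback replaces the uncatalysed substitution by a copper-catalysed Ullmann ether coupling and sets out from phenol 11. Coupling with 2-bromo-3-methoxybenzaldehyde (COc1cccc(C=O)c1Br; CuI, N,N-dimethylglycine, Cs2CO3, dioxane, 90 °C) should arylate the phenoxide in preference to the aliphatic alcohol. It comes back to the route at aldehyde 12 and makes no new compound.

Further compounds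
F1 | step 11 | 2-{3-[2-{2-[4-(2,3-dimethoxy-5-(4,4,5,5-tetramethyl-1,3,2-dioxaborolan-2-yl)phenoxy)phenyl]ethyl}-6-methoxyphenoxy]phenyl}ethanol | OCCc1cccc(c1)Oc1c(OC)cccc1CCc1ccc(cc1)Oc1cc(cc(OC)c1OC)B1OC(C)(C)C(C)(C)O1
F2 | step 11 | {3-[2-{2-[4-(2,3-dimethoxy-5-(4,4,5,5-tetramethyl-1,3,2-dioxaborolan-2-yl)phenoxy)phenyl]ethyl}-6-methoxyphenoxy]phenyl}acetaldehyde | O=CCc1cccc(c1)Oc1c(OC)cccc1CCc1ccc(cc1)Oc1cc(cc(OC)c1OC)B1OC(C)(C)C(C)(C)O1
F3 | step 10 | methyl [3-(2-formyl-6-methoxyphenoxy)phenyl]acetate | COC(=O)Cc1cccc(c1)Oc1c(OC)cccc1C=O
F4 | step 10 | methyl {3-[2-{2-[4-(5-iodo-2,3-dimethoxyphenoxy)phenyl]ethenyl}-6-methoxyphenoxy]phenyl}acetate (E/Z mixture) | COC(=O)Cc1cccc(c1)Oc1c(OC)cccc1C=Cc1ccc(cc1)Oc1cc(I)cc(OC)c1OC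
F5 | step 10 | methyl {3-[2-{2-[4-(5-iodo-2,3-dimethoxyphenoxy)phenyl]ethyl}-6-methoxyphenoxy]phenyl}acetate | COC(=O)Cc1cccc(c1)Oc1c(OC)cccc1CCc1ccc(cc1)Oc1cc(I)cc(OC)c1OC
F0 | step 7 | none | none
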